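Start from the leftover. In ochre at 40.0 h, L and Q together hold 27.8 % of the D and G charged, so 72.2 % of that charge is neither L nor Q.

common to all: D 0.50 M; G 0.50 M
- amber: J 0.36 M; run made earlier
- ochre: J 1.1 M; run made earlier
- spring: J 0.600 M; time 50 h
- dawn: J 1.00 M; time 50 h
- dusk: J 1.50 M; time 50 h

| run | time / h | L / % | Q / % |
|---|---|---|---|
| amber | 3.00 | 0.4 | 0.5 |
| amber | 8.00 | 3.1 | 1.4 |
| amber | 15.0 | 5.3 | 1.2 |
| amber | 25.0 | 4.7 | 3.1 |
| amber | 40.0 | 6.7 | 3.7 |
| ochre | 8.00 | 6.9 | 3.8 |
| ochre | 15.0 | 11.4 | 5.6 |
| ochre | 20.0 | 13.6 | 5.3 |
| ochre | 30.0 | 16.7 | 7.9 |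
| ochre | 40.0 | 18.7 | 9.1 |

(scatter of a reading: 0.5 percentage points)

- J is single-handed; D and G are mirror images of each other, charged as a racemate, each of them at the stated concentration
- an excess is the difference of the two amounts in percent of their sum
- "hardly changes" means that all values lie within two and a half points (for a concentration: within two and a half percent of the largest)
- the handed part of J does not stay in what it makes, so the products of the two hands are mirror images too

* excess of L over Q at the end for spring, dawn, dusk, in this order
* how the row runs (hardly changes / falls all the way / rises, then falls / falls, then rises / rises all the way)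

First find how J enters. From amber to ochre, J rises by a factor of 3.06, and L at 40.0 h rises by a factor of 2.79. Take each hand as first order in J. J then cancels from the ratio of the two rates:

rate of L / rate of Q = selectivity factor · [D]/[G]

The selectivity factor is the rate constant of the D hand over that of the G hand. [D]/[G] starts at one and need not stay there, so the readings do not give that factor directly. Read instead s, the product ratio: the sum of the L readings over the sum of the Q readings, with the course of [D]/[G] folded in.

amber: ΣL/ΣQ = 2.04

ochre: ΣL/ΣQ = 2.12

both runs: s = 2.10

excess = (s − 1)/(s + 1) = 35.5 %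

This s is a reading and carries the scatter. My own reckoning is that spring, dawn and dusk all stand near this excess. L outruns Q in ochre at 40.0 h, so [D]/[G] should sink below one, and I expect a small fall as J rises.

The forecast gives 37 %, 35 % and 32 %, a row that falls all the way. Its ground is “More J means more depletion of the fast hand”.

The flasks give 37.5 %, 36.0 % and 34.3 %, a row that falls all the way.

    J + D → L (k = 4.55 × 10⁻⁴ /M/min)
    J + G → Q (k = 1.96 × 10⁻⁴ /M/min)
    D ⇌ Z (K = 1.40, k = 0.00115 /min)
    G ⇌ Z (K = 1.40, k = 0.00115 /min)
    J → X (k = 3.21 × 10⁻⁴ /min)

The excess from s, 35.5 %, lies between the 34.3 % of dusk and the 36.0 % of dawn. In spring at 50.0 h, D turns into Z, by the forward step alone, 19 times as fast as J and D make L; at the start that ratio is 4.2. Z then stands at 34.3 % and [D]/[G] at 0.956. In dusk at 50.0 h, [D]/[G] is 0.894.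

The readings come from a simulation for substances that don't exist; noise was put on by code.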